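## The problem

Compound 31 is a 3,4,7,8-tetrahydro-2H-chromene-4,7-dione (chromene numbering is used for all ring atoms below, also in precursors). Ring B, a cis-2,3-dimethyl-2,3-dihydropyran-4-one, is fused through the C4a=C8a double bond to ring A, a dearomatised acylphloroglucinol with an enolic C5–OH, a (3S)-hexanoic acid side chain on C6 and a quaternary C8 carrying a prenyl and a cis-1,3-disubstituted cyclobutylmethyl group. The six stereocentres form four mutually remote sets: C2/C3, the side-chain carbon, C8, and the cyclobutane pair. Only C2/C3 are contiguous and can be made in one event; no set can control another. C8 is the hardest: both of its carbon substituents are CH2R groups and its ring neighbours C7 and C8a are sp2, so an enolate at C8 has neither a defined geometry nor a neighbouring stereocentre, and the centre has to be set by a reagent or catalyst. Several groups limit the conditions: the cis C3 centre is alpha to the C4 carbonyl and goes to trans under base (directly or through retro-oxa-Michael opening of ring B); the isopropenylcyclobutane ionises under strong acid to a cyclobutylcarbinyl cation; a prenyl group next to an enolised carbonyl cyclises under acid; the beta-triketone is cleaved by hard nucleophiles; three C=C bonds exclude hydrogenation. The feature that makes the key step possible is ring B itself: O1–C2–C3–C4(=O)–C4a=C8a is a 2,3-dihydro-4H-pyran-4-one, the direct retron of a [4+2] cycloaddition of an aldehyde C=O (O1, C2) with a 1-alkoxy-3-silyloxy diene (C3, C4, C4a, C8a), which forms O1–C8a and C2–C3 and both methyl-bearing centres at once.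

## Retrosynthesis

**31 from 30.** The ester C–O bond of the side chain is the last bond made or broken. The acid is carried as its methyl ester 30 because it has to survive amide bases, and the final unmasking must avoid acid (alkenes) and strong base (C3); a neutral tin hydroxide hydrolysis meets both.

**30 from 28 and 29.** The C8–CH2 bond of the prenyl group is cut. The neighbouring cut, C8–CH2 of the cyclobutylmethyl group, would need a hindered, non-allylic electrophile. Introducing C8 as a quaternary ester enolate would leave its configuration uncontrolled, because an enolate bearing two CH2R groups has no defined geometry. The precursor 28 is a flat chromanone in which C8 is not stereogenic, so one stereocentre fewer has to be carried. The forward reaction must be C-selective, must choose C8 over C6 and oxygen, must deliver the linear prenyl isomer from 29, and must choose one face of the planar ring. This is the one step without direct precedent, and a chiral palladium catalyst is asked to do it.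

**28 from 27.** The C4a=C8a unsaturation is removed. In the saturated compound 27 the C8 proton is an ordinary proton next to a ketone, and ring A can be closed under kinetic base without touching ring B. The forward step is a dehydrogenation that starts at C8a–H, the only C–H that is both allylic to an enol and alpha to oxygen; it also erases the transient centres at C8a, C8 and C6.

**27 from 20 and 24.** The C6–C7 bond (Dieckmann) and the C4a–C5 bond (enolate acylation) are cut, which removes ring A and gives the monocyclic oxanone 20 and the acyclic glutarate 24, the latter carrying the side-chain stereocentre. Cutting C7–C8 or C5–C6 instead would split the glutarate unit and lose its easy desymmetrisation. The forward reaction needs enolisation of 20 at the C4a methylene and not at the C3 methine, and ring closure through C6.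

**20 from 9 and 18.** The C8a–C8 bond is cut. The beta-carbon of the vinylogous ester 9 is the natural acceptor, and a silyl ketene acetal adds under mild Lewis acid catalysis without base. C8 is deliberately brought in as a tertiary carbon; its configuration and that of C8a do not matter because both are planarised later.

**9 from 6 and 7 (key step).** O1–C8a and C2–C3 are cut. Against an aldol-then-cyclise route, the cycloaddition makes both ring bonds and both stereocentres in one catalytic operation and delivers the cis isomer kinetically, without base. The precursors are achiral and have at most twelve carbons. The forward reaction needs endo selectivity, one aldehyde face, and a non-epimerising work-up.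

**6 from 4 and 5; 4 from 1 and 2.** The O–Si bond and then the acyl–vinyl C–C bond are cut; the (3Z) geometry of 6 is what the cis relationship in 9 depends on.

**18 from 10.** The ketene acetal 18 comes from ester 16, and 16 from acid 12 by one-carbon homologation via 14. Acid 12 comes from keto acid 11 by methylenation, and 11 from cleavage of the C2=C3 bond of 10. The cyclobutane and both of its stereocentres come from the chiral pool, and no ring bond is made.

**24 from 21.** Acylating agent 24 comes from hemiester 23, and 23 from the prochiral anhydride 22 of diacid 21; one of two enantiotopic C–O bonds is opened, which sets the side-chain centre on an eight-carbon compound.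

## Roads not taken

**Alternative 1:** The cut runs through the cyclobutane. A crossed intramolecular enone–alkene [2+2] photocycloaddition of an open-chain silyloxy dienone would join the CMe2 carbon to the internal vinyl carbon and the enone alpha-carbon to the terminal CH2, closing the four-membered ring and a cyclopentanone at once to give A1.
- Merits: the bicyclic frame enforces the cis-1,3 relationship; either enantiomer is available from one carbinol centre; the route does not depend on the optical purity of a terpene. In these respects it is better than the chosen plan.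
- Weak points: facial control by a single silyloxy group in a triplet cycloaddition is uncertain. A1 is still several steps from a usable fragment: the cyclopentanone must be cleaved, one carbon adjusted and the ketone methylenated. The photochemical step solves none of the problems at C8, C2/C3 or ring A.
- Comparison: the chosen plan takes the same cyclobutane with both centres from 10 in four steps to 16, and spends its design effort on ring B and C8.

**Alternative 2:** The cut is the C6–CH(propyl) bond plus a lactone C–O bond. An unsaturated six-carbon acyl donor bound to an isothiourea catalyst would be attacked by one nucleophilic carbon of a preformed ring A trione, and the neighbouring enol oxygen would lactonise to give A2.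
- Merits: the side-chain centre and the C6–C bond form in one catalytic step on an advanced intermediate, and no strong-base ring closure is needed. That is at least as economical as the anhydride opening to 23 followed by the acylation–Dieckmann sequence.
- Weak points: the trione offers two nucleophilic carbons and several enol oxygens, and the only element that distinguishes them is the remote quaternary C8. Beta-alkyl acyl donors are the less reactive class in this catalysis. C8 must already be in place, and ring B still has to be built afterwards on a base-sensitive trione, where the cis C2/C3 pair is the kinetic and not the thermodynamic arrangement.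
- Comparison: the chosen plan sets the side-chain centre on the small anhydride 22 and the cis pair in 9 before anything sensitive exists. What it gives up is the late, convergent entry of the side chain.

**Alternative 3:** The cuts are C4a–C8a and C6–C7 of ring A. A methyl ketone enolate is acylated by an acid chloride, and the diketone dianion closes onto a methyl ester to give A3, with C8 and the side chain in place.
- Merits: the C8 configuration is fixed early in an acyclic precursor by which of its two carbonyl groups is the ketone and which the ester. It never depends on a late facial choice, which is clearly better than the chosen plan's catalyst-controlled quaternisation in step 15. The ring closure is the same reaction type as step 13, so it is equally credible.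
- Weak points: A3 has no ring B. That ring must be added last by acylation and oxa-Michael closure on a trione with two competing enol oxygens, under conditions that equilibrate C3 and favour the trans isomer.
- Comparison: the chosen plan makes ring B first, catalytically and as the cis isomer, and never exposes it to equilibrating base. It pays for this with the unprecedented step 15.

Key step: step 3

Assumption: the antipodes of the chromium catalyst (step 3), the cinchona catalyst (step 11) and the diphosphine ligand (step 15) are written as expected by analogy; both antipodes of each are available, so the sense of induction is settled by choosing the antipode in a pilot run, not by changing the route.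

Assumption: (1R,5R)-alpha-pinene of high enantiomeric purity, 3-propylpentanedioic acid and carbonate 29 are taken as commercial.

## Route

Step 1
Reactants: 1 propanoyl chloride; 2 methoxyethene
Product: 4 (E)-1-methoxypent-1-en-3-one, via 1-chloro-1-methoxypentan-3-one 3 (not isolated)
Conditions: excess 2, no solvent, 0 °C to rt; then Et3N, Et2O, 0 °C
Reagents that add atoms: none
Why: Acylation of the enol ether gives the beta-chloro-beta-methoxy ketone, and amine-induced loss of HCl gives the (E)-beta-methoxy enone (vinyl ether acylation and dehydrochlorination); the amine is added only after the acylation so that no ketene forms.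

Step 2
Reactants: 4 (E)-1-methoxypent-1-en-3-one; 5 triethylsilyl trifluoromethanesulfonate
Product: 6 (1E,3Z)-1-methoxy-3-(triethylsilyloxy)penta-1,3-diene
Conditions: Et3N, Et2O, −78 to 0 °C
Reagents that add atoms: none
Why: Soft enolisation of the ethyl ketone with silyl triflate and amine should give the cross-conjugated silyl enol ether with (Z) geometry, the isomer in which the methyl group avoids the vinyl group.

Step 3
Reactants: 6 (1E,3Z)-1-methoxy-3-(triethylsilyloxy)penta-1,3-diene; 7 acetaldehyde
Product: 9 (2R,3S)-2,3-dimethyl-2,3-dihydro-4H-pyran-4-one, via silyl cycloadduct 8 (not isolated)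
Conditions: 7 (3 equiv), CrCl(L) (3 mol%; H2L = (1S,2R)-1-{[3-(adamantan-1-yl)-2-hydroxy-5-methylbenzylidene]amino}indan-2-ol), powdered 4 Å molecular sieves, t-BuOMe, 4 °C, closed vessel; then CF3CO2H, CH2Cl2, 0 °C
Reagents that add atoms: none
Why: The trivalent chromium centre of CrCl(L) binds the aldehyde oxygen, and the diene adds in a concerted, asynchronous [4+2] cycloaddition in which C2–C3 bonding leads and O1–C8a bonding follows. The closest known reaction type is the Lewis-acid-catalysed enantioselective hetero-Diels–Alder reaction of aldehydes with 1-alkoxy-3-silyloxy dienes, for which tridentate Schiff-base chromium chlorides are established with aliphatic aldehydes and (Z)-configured dienes. Ring B closes in this single intermolecular cycloaddition, both ring bonds forming in one six-membered pericyclic array. C2 is set by the aldehyde face left open in the chiral pocket of the catalyst. C3 is set relative to C2 by the endo approach of the aldehyde methyl group together with the (3Z) geometry of 6, which places the two methyl groups cis. The step needs regiochemistry, endo selectivity and one aldehyde face: the first is fixed by the polarity of the diene (nucleophilic C4 to the carbonyl carbon), the second by the outside position of the diene methyl group, the third by the ligand. Trifluoroacetic acid then cleaves the silyl enol ether of 8 and expels methanol; protonation occurs at C4a, so the cis C3 centre is not touched.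

Step 4
Reactants: 10 (1R,5R)-2,6,6-trimethylbicyclo[3.1.1]hept-2-ene
Product: 11 2-[(1S,3S)-3-acetyl-2,2-dimethylcyclobutyl]acetic acid
Conditions: RuCl3 hydrate (2 mol%), NaIO4 (4 equiv), MeCN/EtOAc/H2O, rt
Reagents that add atoms: sodium periodate, [Na+].[O-]I(=O)(=O)=O; water, O
Why: RuO4 formed in the flask cleaves the trisubstituted alkene to the methyl ketone and the carboxylic acid (oxidative alkene cleavage); the two ring centres are not involved, so the cis-1,3 relationship and the absolute configuration come unchanged from the chiral pool.

Step 5
Reactants: 11 2-[(1S,3S)-3-acetyl-2,2-dimethylcyclobutyl]acetic acid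
Product: 12 2-[(1S,3R)-2,2-dimethyl-3-(prop-1-en-2-yl)cyclobutyl]acetic acid
Conditions: Ph3PCH3Br (2.5 equiv), KOtBu (2.5 equiv), THF, 0 °C to rt
Reagents that add atoms: methyltriphenylphosphonium bromide, C[P+](c1ccccc1)(c1ccccc1)c1ccccc1.[Br-]
Why: Wittig methylenation of the methyl ketone with the carboxylate as a spectator; the non-stabilised ylide reacts faster than it enolises the ketone, so the acetyl-bearing centre should stay cis (the descriptor changes only because the priorities change).

Step 6
Reactants: 12 2-[(1S,3R)-2,2-dimethyl-3-(prop-1-en-2-yl)cyclobutyl]acetic acid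
Product: 14 1-diazo-3-[(1S,3R)-2,2-dimethyl-3-(prop-1-en-2-yl)cyclobutyl]propan-2-one, via mixed anhydride 13 (not isolated)
Conditions: i-BuOCOCl, N-methylmorpholine, THF, −15 °C; then CH2N2, Et2O, 0 °C
Reagents that add atoms: diazomethane, C=[N+]=[N-]
Why: Acylation of diazomethane by a mixed carbonic anhydride (first half of the Arndt–Eistert homologation); the anhydride is used in place of an acid chloride so that no HCl meets the acid-labile isopropenylcyclobutane.

Step 7
Reactants: 14 1-diazo-3-[(1S,3R)-2,2-dimethyl-3-(prop-1-en-2-yl)cyclobutyl]propan-2-one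
Product: 16 methyl 3-[(1R,3R)-2,2-dimethyl-3-(prop-1-en-2-yl)cyclobutyl]propanoate, via ketene 15 (not isolated)
Conditions: PhCO2Ag (10 mol%), Et3N, MeOH, rt, dark
Reagents that add atoms: methanol, CO
Why: Silver-promoted Wolff rearrangement gives the ketene, which methanol traps as the homologous ester; only the CH2 group migrates, so no stereocentre is affected (the ring descriptor changes with the priorities).

Step 8
Reactants: 16 methyl 3-[(1R,3R)-2,2-dimethyl-3-(prop-1-en-2-yl)cyclobutyl]propanoate
Product: 18 {1-methoxy-3-[(1S,3R)-2,2-dimethyl-3-(prop-1-en-2-yl)cyclobutyl]prop-1-en-1-yl}oxy(trimethyl)silane (E/Z mixture), via lithium enolate 17 (not isolated)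
Conditions: LiN(iPr)2, THF, −78 °C; Me3SiCl, −78 °C to rt; non-aqueous work-up
Reagents that add atoms: chlorotrimethylsilane, C[Si](C)(C)Cl
Why: O-Silylation of the ester enolate gives the ketene silyl acetal; its double-bond geometry is immaterial because the carbon it will become (C8) is planarised again in step 14.

Step 9
Reactants: 9 (2R,3S)-2,3-dimethyl-2,3-dihydro-4H-pyran-4-one; 18 ketene silyl acetal
Product: 20 methyl 2-[(2S,5S,6R)-5,6-dimethyl-4-oxooxan-2-yl]-3-[(1S,3R)-2,2-dimethyl-3-(prop-1-en-2-yl)cyclobutyl]propanoate (both epimers at C8), via trimethylsilyl enol ether 19 (not isolated)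
Conditions: Me3SiOTf (10 mol%), 2,6-di-tert-butyl-4-methylpyridine (10 mol%), CH2Cl2, −78 °C; then aq. citric acid, THF, 0 °C
Reagents that add atoms: none
Why: Mukaiyama–Michael addition to the beta-carbon of the vinylogous ester forms C8a–C8 by axial attack anti to the C2 methyl group (2,6-trans oxanone); the enol silane forms toward C4a, so C3 is never enolised, and the new centres at C8a and C8 need no control because step 14 removes them.

Step 10
Reactants: 21 3-propylpentanedioic acid
Product: 22 4-propyloxane-2,6-dione
Conditions: Ac2O, reflux; distillation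
Reagents that add atoms: none
Why: Dehydrative ring closure of a 1,5-diacid to the six-membered cyclic anhydride by anhydride exchange.

Step 11
Reactants: 22 4-propyloxane-2,6-dione
Product: 23 (3R)-5-methoxy-5-oxo-3-propylpentanoic acid
Conditions: MeOH (10 equiv), (DHQ)2AQN (hydroquinine anthraquinone-1,4-diyl diether, 30 mol%), Et2O, −40 °C
Reagents that add atoms: methanol, CO
Why: Cinchona-alkaloid-catalysed alcoholysis of a prochiral 3-substituted glutaric anhydride; the catalyst acts as a chiral general base and opens one of the two enantiotopic carbonyl groups, which sets the side-chain stereocentre.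

Step 12
Reactants: 23 (3R)-5-methoxy-5-oxo-3-propylpentanoic acid
Product: 24 methyl (3R)-5-(1H-benzotriazol-1-yl)-5-oxo-3-propylpentanoate
Conditions: 1H-benzotriazole, N,N'-dicyclohexylcarbodiimide, CH2Cl2, 0 °C to rt
Reagents that add atoms: 1H-benzotriazole, c1ccc2[nH]nnc2c1
Why: Carbodiimide coupling gives the N-acylbenzotriazole, a neutral acyl donor known to acylate ketone enolates on carbon; the stereocentre is beta to the activated carbonyl and cannot racemise.

Step 13
Reactants: 20 keto ester; 24 methyl (3R)-5-(1H-benzotriazol-1-yl)-5-oxo-3-propylpentanoate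
Product: 27 methyl (3S)-3-[(2R,3S,8aR)-8-{[(1S,3R)-2,2-dimethyl-3-(prop-1-en-2-yl)cyclobutyl]methyl}-5-hydroxy-2,3-dimethyl-4,7-dioxo-3,4,6,7,8,8a-hexahydro-2H-chromen-6-yl]hexanoate (epimers at C6 and C8; enol tautomers), via lithium enolate 25 (not isolated), via beta-diketone 26 (not isolated)
Conditions: LiN(iPr)2 (1.05 equiv), THF, −78 °C; 24; then LiN(SiMe3)2 (2.5 equiv), −78 to 0 °C; aq. NH4Cl
Reagents that add atoms: none
Why: Kinetic deprotonation takes the C4a methylene and not the C3 methine, and the enolate is C-acylated by the N-acylbenzotriazole (Claisen-type acylation, C4a–C5). The diketonate is then deprotonated at the C6 methylene and this carbon attacks the C7 methyl ester (Dieckmann condensation, 6-exo-trig, C6–C7). C3 is protected because the C4 carbonyl is tied up in the diketonate and the less substituted sites are deprotonated first.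

Step 14
Reactants: 27 bicyclic triketone
Product: 28 methyl (3S)-3-[(2R,3S)-8-{[(1S,3R)-2,2-dimethyl-3-(prop-1-en-2-yl)cyclobutyl]methyl}-5,7-dihydroxy-2,3-dimethyl-4-oxo-3,4-dihydro-2H-chromen-6-yl]hexanoate
Conditions: 2,3-dichloro-5,6-dicyano-1,4-benzoquinone (1.05 equiv), 1,4-dioxane, 10 °C to rt
Reagents that add atoms: none
Why: The quinone abstracts hydride from C8a–H, which is allylic to the C4a=C5 enol and alpha to O1; loss of a proton and tautomerisation give the phloroglucinol-type arene (quinone dehydrogenation, as in flavanone-to-flavone oxidation). All diastereomers of 27 converge because C8a, C8 and C6 become sp2.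

Step 15
Reactants: 28 chromanone; 29 tert-butyl 2-methylbut-3-en-2-yl carbonate
Product: 30 methyl (3S)-3-[(2R,3S,8R)-8-{[(1S,3R)-2,2-dimethyl-3-(prop-1-en-2-yl)cyclobutyl]methyl}-5-hydroxy-2,3-dimethyl-8-(3-methylbut-2-en-1-yl)-4,7-dioxo-3,4,7,8-tetrahydro-2H-chromen-6-yl]hexanoate
Conditions: Pd2(dba)3·CHCl3 (2.5 mol%), (1R,2R)-N,N'-bis[2-(diphenylphosphanyl)benzoyl]cyclohexane-1,2-diamine (7.5 mol%), 29 (1.1 equiv), THF, 0 °C to rt
Reagents that add atoms: none
Why: Proposed new method: zerovalent palladium ionises 29 to a (1,1-dimethylallyl)palladium cation, carbon dioxide and tert-butoxide, which deprotonates the C7–OH (the vinylogous acid); the phenoxide attacks outer-sphere through C8 at the unsubstituted allyl terminus, and the chiral diphosphine pocket chooses the ring face, which sets C8 under catalyst control while O-prenylation stays reversible under palladium and C6 is shielded by its branched side chain; the closest known reaction types are the palladium-catalysed intermolecular asymmetric allylic dearomatisation of substituted 2-naphthols and the non-asymmetric palladium-catalysed dearomative C-allylation of acylphloroglucinols.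

Step 16
Reactants: 30 methyl ester
Product: 31 (3S)-3-[(2R,3S,8R)-8-{[(1S,3R)-2,2-dimethyl-3-(prop-1-en-2-yl)cyclobutyl]methyl}-5-hydroxy-2,3-dimethyl-8-(3-methylbut-2-en-1-yl)-4,7-dioxo-3,4,7,8-tetrahydro-2H-chromen-6-yl]hexanoic acid
Conditions: Me3SnOH (5 equiv), ClCH2CH2Cl, 70 °C; then 5% aq. KHSO4, 0 °C, brief
Reagents that add atoms: trimethyltin hydroxide, C[Sn](C)(C)O
Why: Near-neutral hydrolysis of a methyl ester by trimethyltin hydroxide; no strong acid meets the alkenes and no strong base meets C3 or the triketone, so no stereocentre is touched.

## Compound list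

1 | propanoyl chloride | CCC(=O)Cl | starting material
2 | methoxyethene | COC=C | starting material
3 | 1-chloro-1-methoxypentan-3-one | CCC(=O)CC(Cl)OC | intermediate (not isolated)
4 | (E)-1-methoxypent-1-en-3-one | CCC(=O)/C=C/OC | intermediate
5 | triethylsilyl trifluoromethanesulfonate | CC[Si](CC)(CC)OS(=O)(=O)C(F)(F)F | starting material
6 | (1E,3Z)-1-methoxy-3-(triethylsilyloxy)penta-1,3-diene | CO/C=C/C(=C/C)O[Si](CC)(CC)CC | intermediate
7 | acetaldehyde | CC=O | starting material
8 | (2R,3S,6R)-6-methoxy-2,3-dimethyl-4-(triethylsilyloxy)-3,6-dihydro-2H-pyran | CO[C@@H]1O[C@H](C)[C@H](C)C(O[Si](CC)(CC)CC)=C1 | intermediate (not isolated)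
9 | (2R,3S)-2,3-dimethyl-2,3-dihydro-4H-pyran-4-one | C1=CO[C@H](C)[C@H](C)C1=O | intermediate
10 | (1R,5R)-2,6,6-trimethylbicyclo[3.1.1]hept-2-ene | CC1=CC[C@@H]2C[C@H]1C2(C)C | starting material
11 | 2-[(1S,3S)-3-acetyl-2,2-dimethylcyclobutyl]acetic acid | CC(=O)[C@H]1C[C@@H](CC(=O)O)C1(C)C | intermediate
12 | 2-[(1S,3R)-2,2-dimethyl-3-(prop-1-en-2-yl)cyclobutyl]acetic acid | C=C(C)[C@H]1C[C@@H](CC(=O)O)C1(C)C | intermediate
13 | 2-[(1S,3R)-2,2-dimethyl-3-(prop-1-en-2-yl)cyclobutyl]acetic 2-methylpropyl carbonic anhydride | C=C(C)[C@H]1C[C@@H](CC(=O)OC(=O)OCC(C)C)C1(C)C | intermediate (not isolated)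
14 | 1-diazo-3-[(1S,3R)-2,2-dimethyl-3-(prop-1-en-2-yl)cyclobutyl]propan-2-one | C=C(C)[C@H]1C[C@@H](CC(=O)C=[N+]=[N-])C1(C)C | intermediate
15 | 3-[(1S,3R)-2,2-dimethyl-3-(prop-1-en-2-yl)cyclobutyl]prop-1-en-1-one | C=C(C)[C@H]1C[C@@H](CC=C=O)C1(C)C | intermediate (not isolated)
16 | methyl 3-[(1R,3R)-2,2-dimethyl-3-(prop-1-en-2-yl)cyclobutyl]propanoate | C=C(C)[C@H]1C[C@@H](CCC(=O)OC)C1(C)C | intermediate
17 | lithium 1-methoxy-3-[(1S,3R)-2,2-dimethyl-3-(prop-1-en-2-yl)cyclobutyl]prop-1-en-1-olate | C=C(C)[C@H]1C[C@@H](CC=C(OC)O[Li])C1(C)C | intermediate (not isolated)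
18 | {1-methoxy-3-[(1S,3R)-2,2-dimethyl-3-(prop-1-en-2-yl)cyclobutyl]prop-1-en-1-yl}oxy(trimethyl)silane, E/Z mixture | C=C(C)[C@H]1C[C@@H](CC=C(OC)O[Si](C)(C)C)C1(C)C | intermediate
19 | methyl 2-[(2S,5S,6R)-5,6-dimethyl-4-(trimethylsilyloxy)-5,6-dihydro-2H-pyran-2-yl]-3-[(1S,3R)-2,2-dimethyl-3-(prop-1-en-2-yl)cyclobutyl]propanoate, both C8 epimers | C=C(C)[C@H]1C[C@@H](CC(C(=O)OC)[C@@H]2C=C(O[Si](C)(C)C)[C@@H](C)[C@@H](C)O2)C1(C)C | intermediate (not isolated)
20 | methyl 2-[(2S,5S,6R)-5,6-dimethyl-4-oxooxan-2-yl]-3-[(1S,3R)-2,2-dimethyl-3-(prop-1-en-2-yl)cyclobutyl]propanoate, both C8 epimers | C=C(C)[C@H]1C[C@@H](CC(C(=O)OC)[C@@H]2CC(=O)[C@@H](C)[C@@H](C)O2)C1(C)C | intermediate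
21 | 3-propylpentanedioic acid | CCCC(CC(=O)O)CC(=O)O | starting material
22 | 4-propyloxane-2,6-dione | CCCC1CC(=O)OC(=O)C1 | intermediate
23 | (3R)-5-methoxy-5-oxo-3-propylpentanoic acid | OC(=O)C[C@@H](CCC)CC(=O)OC | intermediate
24 | methyl (3R)-5-(1H-benzotriazol-1-yl)-5-oxo-3-propylpentanoate | O=C(C[C@@H](CCC)CC(=O)OC)n1nnc2ccccc21 | intermediate
25 | lithium C4–C4a enolate of 20 | C=C(C)[C@H]1C[C@@H](CC(C(=O)OC)[C@@H]2C=C(O[Li])[C@@H](C)[C@@H](C)O2)C1(C)C | intermediate (not isolated)
26 | methyl (3R)-5-[(2S,5S,6R)-2-{1-methoxy-1-oxo-3-[(1S,3R)-2,2-dimethyl-3-(prop-1-en-2-yl)cyclobutyl]propan-2-yl}-5,6-dimethyl-4-oxooxan-3-yl]-5-oxo-3-propylpentanoate, epimers at C4a and C8 | C=C(C)[C@H]1C[C@@H](CC(C(=O)OC)[C@@H]2C(C(=O)C[C@@H](CCC)CC(=O)OC)C(=O)[C@@H](C)[C@@H](C)O2)C1(C)C | intermediate (not isolated)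
27 | methyl (3S)-3-[(2R,3S,8aR)-8-{[(1S,3R)-2,2-dimethyl-3-(prop-1-en-2-yl)cyclobutyl]methyl}-5-hydroxy-2,3-dimethyl-4,7-dioxo-3,4,6,7,8,8a-hexahydro-2H-chromen-6-yl]hexanoate, epimers at C6 and C8 | C=C(C)[C@H]1C[C@@H](CC2C(=O)C([C@@H](CCC)CC(=O)OC)C(O)=C3C(=O)[C@@H](C)[C@@H](C)O[C@H]23)C1(C)C | intermediate
28 | methyl (3S)-3-[(2R,3S)-8-{[(1S,3R)-2,2-dimethyl-3-(prop-1-en-2-yl)cyclobutyl]methyl}-5,7-dihydroxy-2,3-dimethyl-4-oxo-3,4-dihydro-2H-chromen-6-yl]hexanoate | C=C(C)[C@H]1C[C@@H](Cc2c(O)c([C@@H](CCC)CC(=O)OC)c(O)c3c2O[C@H](C)[C@H](C)C3=O)C1(C)C | intermediate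
29 | tert-butyl 2-methylbut-3-en-2-yl carbonate | C=CC(C)(C)OC(=O)OC(C)(C)C | starting material
30 | methyl (3S)-3-[(2R,3S,8R)-8-{[(1S,3R)-2,2-dimethyl-3-(prop-1-en-2-yl)cyclobutyl]methyl}-5-hydroxy-2,3-dimethyl-8-(3-methylbut-2-en-1-yl)-4,7-dioxo-3,4,7,8-tetrahydro-2H-chromen-6-yl]hexanoate | C=C(C)[C@H]1C[C@@H](C[C@@]2(CC=C(C)C)C(=O)C([C@@H](CCC)CC(=O)OC)=C(O)C3=C2O[C@H](C)[C@H](C)C3=O)C1(C)C | intermediate
31 | (3S)-3-[(2R,3S,8R)-8-{[(1S,3R)-2,2-dimethyl-3-(prop-1-en-2-yl)cyclobutyl]methyl}-5-hydroxy-2,3-dimethyl-8-(3-methylbut-2-en-1-yl)-4,7-dioxo-3,4,7,8-tetrahydro-2H-chromen-6-yl]hexanoic acid | C=C(C)[C@H]1C[C@@H](C[C@@]2(CC=C(C)C)C(=O)C([C@@H](CCC)CC(=O)O)=C(O)C3=C2O[C@H](C)[C@H](C)C3=O)C1(C)C | target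

## Step count and least certain steps

Total: 16 steps. Longest linear sequence: 10 steps (steps 4–9 and 13–16, from 10). The ring B branch (steps 1–3) and the glutarate branch (steps 10–12) have three steps each.

**Step 15 (the step proposed as a new method).** The likely failures are insufficient discrimination of the two faces of the planar C8 by the ligand, and competing attack through oxygen, through C6, or at the substituted allyl terminus. The fallback gives up catalyst control and uses known chemistry. It sets out from 28 and comes back at 30. With achiral Pd(PPh3)4 (zerovalent palladium) and 29, or with prenyl bromide and aqueous hydroxide as in the classical C-prenylation of lupulone-type acylphloroglucinols, 28 should be alkylated at C8 without facial preference. This gives 30 together with its C8 epimer, methyl (3S)-3-[(2R,3S,8S)-…]hexanoate F1. The two are diastereomers and would be separated by preparative chromatography.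

**Step 3 (key step).** The small aldehyde may be differentiated poorly by the catalyst, some of it may be lost by evaporation or self-condensation, and C3 may epimerise during the acid-induced loss of methanol. The fallback builds the same ring from an auxiliary-controlled aldol; it sets out from 7 and comes back at 9.
- The dibutylboron enolate of (4S)-4-benzyl-3-propanoyl-1,3-oxazolidin-2-one (Bu2BOTf, i-Pr2NEt, CH2Cl2, −78 °C) adds to 7 in an Evans syn-aldol reaction to give (4S)-4-benzyl-3-[(2S,3R)-3-hydroxy-2-methylbutanoyl]-1,3-oxazolidin-2-one F2.
- AlMe3 and N,O-dimethylhydroxylamine hydrochloride convert F2 into (2S,3R)-3-hydroxy-N-methoxy-N,2-dimethylbutanamide F3.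
- Excess HC≡CMgBr converts F3 into (4S,5R)-5-hydroxy-4-methylhex-1-yn-3-one F4.
- A silver-catalysed 6-endo-dig oxa-Michael cyclisation of F4 (AgOTf, CH2Cl2) closes O1–C8a and gives 9 without base.

**Step 13.** Proton transfer from the newly formed diketone to unreacted enolate may let the enolate equilibrate toward C3 (epimerisation). Acylation may go to oxygen, or the dianion may form at C3 instead of C6. The fallback replaces the acylation by an aldol addition and an oxidation; it sets out from 23 and 20 and comes back at 26.
- Acid 23 is converted with oxalyl chloride into methyl (3S)-5-chloro-5-oxo-3-propylpentanoate F5.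
- F5 is reduced with LiAlH(OtBu)3 at −78 °C to methyl (3R)-5-oxo-3-propylpentanoate F6.
- The kinetic lithium enolate 25 of 20 adds to F6 to give the beta-hydroxy ketone F7 (aldol adduct at C4a).
- Dess–Martin oxidation of F7 gives 26, which is then isolated and closed to 27 with LiN(SiMe3)2 as in step 13.

**Step 14.** The electron-rich product 28 may be over-oxidised by the quinone at its benzylic positions before all of 27 is consumed. The fallback changes the mechanism from hydride abstraction to a palladium enolate pathway; it sets out from 27 and comes back at 28. Aerobic dehydrogenation with Pd(O2CCF3)2 (5 mol%, divalent palladium) in DMSO under O2, run without a sulfonic acid additive, should palladate the enolised triketone at carbon and remove C8a–H by beta-hydride elimination. This is the known palladium-catalysed dehydrogenation of cyclohexanones to phenols; the oxidant is too weak to attack the phenol product.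

## Further compounds

F1 | step 15 | methyl (3S)-3-[(2R,3S,8S)-8-{[(1S,3R)-2,2-dimethyl-3-(prop-1-en-2-yl)cyclobutyl]methyl}-5-hydroxy-2,3-dimethyl-8-(3-methylbut-2-en-1-yl)-4,7-dioxo-3,4,7,8-tetrahydro-2H-chromen-6-yl]hexanoate | C=C(C)[C@H]1C[C@@H](C[C@]2(CC=C(C)C)C(=O)C([C@@H](CCC)CC(=O)OC)=C(O)C3=C2O[C@H](C)[C@H](C)C3=O)C1(C)C
F2 | step 3 | (4S)-4-benzyl-3-[(2S,3R)-3-hydroxy-2-methylbutanoyl]-1,3-oxazolidin-2-one | O[C@H](C)[C@H](C)C(=O)N1C(=O)OC[C@@H]1Cc1ccccc1
F3 | step 3 | (2S,3R)-3-hydroxy-N-methoxy-N,2-dimethylbutanamide | O[C@H](C)[C@H](C)C(=O)N(C)OC
F4 | step 3 | (4S,5R)-5-hydroxy-4-methylhex-1-yn-3-one | O[C@H](C)[C@H](C)C(=O)C#C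
F5 | step 13 | methyl (3S)-5-chloro-5-oxo-3-propylpentanoate | O=C(Cl)C[C@@H](CCC)CC(=O)OC
F6 | step 13 | methyl (3R)-5-oxo-3-propylpentanoate | O=CC[C@@H](CCC)CC(=O)OC
F7 | step 13 | methyl (3R)-5-hydroxy-5-[(2S,5S,6R)-2-{1-methoxy-1-oxo-3-[(1S,3R)-2,2-dimethyl-3-(prop-1-en-2-yl)cyclobutyl]propan-2-yl}-5,6-dimethyl-4-oxooxan-3-yl]-3-propylpentanoate, mixture at the carbinol carbon, C4a and C8 | C=C(C)[C@H]1C[C@@H](CC(C(=O)OC)[C@@H]2C(C(O)C[C@@H](CCC)CC(=O)OC)C(=O)[C@@H](C)[C@@H](C)O2)C1(C)C
F0 | step 14 | none | none
A1 | alternative 1 | 3-(tert-butyldimethylsilyloxy)-5,5-dimethylbicyclo[2.1.1]hexan-2-one | O=C1[C@H](O[Si](C)(C)C(C)(C)C)[C@@H]2C[C@H]1C2(C)C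
A2 | alternative 2 | ring A enol lactone carrying the propyl stereocentre | C=C(C)[C@H]1C[C@@H](C[C@@]2(CC=C(C)C)C(=O)C3=C(CC2=O)OC(=O)C[C@@H]3CCC)C1(C)C
A3 | alternative 3 | ring A trione with C8 and the tert-butyl ester side chain in place | C=C(C)[C@H]1C[C@@H](C[C@@]2(CC=C(C)C)C(=O)C([C@@H](CCC)CC(=O)OC(C)(C)C)=C(O)CC2=O)C1(C)C
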